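The synthesis rests on disconnecting ring B of the right-hand decalin at C9–C10. The quaternary, methyl-bearing C10, set between ring-fusion C5 and chain-bearing C9 and neighboured by oxygenated C6 and C7, corresponds to the vinylic methyl carbon of a bicyclo[2.2.2]octenol made from creosol. A single anionic oxy-Cope rearrangement forges C9–C10, closes ring B, relays the resolved bridgehead configuration to C10 and unveils the C7 ketone next to a C6 ketal, the latent diosphenol. The precursor is a 2-alkenyl-3,3-dimethoxy-5-methylbicyclo[2.2.2]oct-5-en-2-ol whose alkenyl arm (C8, C9, C11, C12) already ends in the complete oxepane-fused cyclohexane, assembled beforehand by an epoxide-opening cascade.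

Key step: step 14

Numbering: the right half is numbered C1–C10 as a terpenoid decalin (C3 ketone, C4 gem-dimethyl, C5 and C10 fusion atoms, C6 and C7 diosphenol carbons, C8 methyl-bearing, C9 chain-bearing); C11–C12 is the ethylene linker. The left half is numbered as a 1-benzoxepine (O1, C2–C5, C5a, C6–C9, C9a). "Bx-OTBS", "Bx-OH" and "Bx=O" stand for the (5aR,6S,7S,9aR)-2,2,5a,7-tetramethyldecahydro-1-benzoxepin-6-yl group carrying at C3 an (R)-tert-butyldimethylsilyloxy group, an (R)-hydroxyl group or a ketone.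

Assumption: the absolute configuration of the resolved bicyclic ketone is assigned independently (vibrational circular dichroism or X-ray analysis of a crystalline derivative) before it is carried on; the orientation of the sulfonyl group in the Diels–Alder adduct is of no consequence because the group is removed in the next step.

Step 1
Reactants: 1 creosol (2-methoxy-4-methylphenol); 2 phenyl vinyl sulfone
Product: 4 racemic 3,3-dimethoxy-5-methyl-7-(phenylsulfonyl)bicyclo[2.2.2]oct-5-en-2-one, via masked o-benzoquinone 3 (not isolated)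
Conditions: PhI(OAc)2, MeOH, 2 (5 equiv), 0 to 25 °C
Reagents that add atoms: methanol, CO
Why: Oxidative ketalisation of the phenol should give 6,6-dimethoxy-4-methylcyclohexa-2,4-dienone 3, which the excess electron-poor alkene intercepts in a Diels–Alder reaction that turns C2 and C5 of the dienone into the bridgeheads and leaves the methyl-bearing alkene carbon beside the ketal-side bridgehead.

Step 2
Reactants: 4 racemic sulfonyl bicyclooctenone
Product: 5 racemic 3,3-dimethoxy-5-methylbicyclo[2.2.2]oct-5-en-2-one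
Conditions: Na(Hg) (6%), Na2HPO4, MeOH–THF, −20 °C
Reagents that add atoms: none
Why: Reductive desulfonylation by electron transfer from Na(Hg) under cold, buffered conditions exchanges C–S for C–H, so that the vinyl sulfone has acted as an ethylene equivalent, while the non-enolisable ketone and the ketal should persist.

Step 3
Reactants: 5 racemic 3,3-dimethoxy-5-methylbicyclo[2.2.2]oct-5-en-2-one
Product: 6 (1R,4S)-3,3-dimethoxy-5-methylbicyclo[2.2.2]oct-5-en-2-one
Conditions: preparative supercritical-fluid chromatography, amylose tris(3,5-dimethylphenylcarbamate) phase, CO2–i-PrOH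
Reagents that add atoms: none
Why: Resolution of the racemate on a chiral stationary phase should deliver the enantiomer whose bridgehead configuration is later copied to C10, and the rigid bicycle rules out any later epimerisation of these centres.

Step 4
Reactants: 7 (E)-geranylacetone [(5E)-6,10-dimethylundeca-5,9-dien-2-one]
Product: 8 (5R,6R,9R)-5,6:9,10-diepoxy-6,10-dimethylundecan-2-one
Conditions: D-fructose-derived Shi ketone (30 mol% per alkene), KHSO5 (Oxone), K2CO3, Bu4NHSO4, MeCN–CH2(OMe)2–aqueous buffer pH 10.5, 0 °C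
Reagents that add atoms: potassium peroxymonosulfate KHSO5, [K+].[O-]S(=O)(=O)OO
Why: Shi asymmetric epoxidation, in which the chiral dioxirane formed from the ketone catalyst epoxidises both trisubstituted alkenes through a spiro transition state and sets the 5R,6R and 9R centres under reagent control.

Step 5
Reactants: 8 (5R,6R,9R)-diepoxy ketone; 9 benzyloxyacetaldehyde
Product: 11 (7R,8R,11R)-1-(benzyloxy)-7,8:11,12-diepoxy-2-hydroxy-8,12-dimethyltridecan-4-one as a mixture of C2 epimers, via lithium enolate 10 (not isolated)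
Conditions: LiN(i-Pr)2, THF, −78 °C; then 9; aqueous NH4Cl
Reagents that add atoms: none
Why: Kinetic deprotonation of the methyl ketone at its CH3 group and aldol addition to the aldehyde join future ring carbon C6 of the benzoxepine to linker carbon C12, the epoxides being inert to the enolate at −78 °C and the new carbinol centre being removed in step 6.

Step 6
Reactants: 11 aldol adduct (C2 epimers)
Product: 13 (2E,7R,8R,11R)-1-(benzyloxy)-7,8:11,12-diepoxy-8,12-dimethyltridec-2-en-4-one, via mesylate 12 (not isolated)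
Conditions: MsCl, Et3N, CH2Cl2, 0 to 25 °C
Reagents that add atoms: none
Why: Mesylation followed by E1cB elimination of the β-sulfonyloxy ketone should give the conjugated enone in its thermodynamically preferred E geometry.

Step 7
Reactants: 13 (2E)-diepoxy enone
Product: 14 tert-butyl{[(3Z,7R,8R,11R)-1-(benzyloxy)-7,8:11,12-diepoxy-8,12-dimethyltridec-3-en-4-yl]oxy}dimethylsilane
Conditions: t-BuMe2SiH, Pt2[(CH2=CHSiMe2)2O]3 (Karstedt catalyst, 1 mol%), toluene, 60 °C
Reagents that add atoms: tert-butyldimethylsilane, CC(C)(C)[SiH](C)C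
Why: Platinum-catalysed 1,4-hydrosilylation of the enone places hydride on C2 and silicon on oxygen, which fixes the silyl enol ether on the side that must become ring carbon C6, mainly as the Z isomer from the s-cis enone.

Step 8
Reactants: 14 diepoxy silyl enol ether
Product: 15 (3R,5aR,6R,9aR)-6-[2-(benzyloxy)ethyl]-3-[(tert-butyldimethylsilyl)oxy]-2,2,5a-trimethyloctahydro-1-benzoxepin-7(2H)-one
Conditions: t-BuMe2SiOTf (0.3 equiv), 2,6-di-tert-butyl-4-methylpyridine, CH2Cl2, −78 °C; aqueous NaHCO3
Reagents that add atoms: none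
Why: Lewis-acid-promoted epoxide-opening cascade (tandem oxa- and carbacyclisation) without a persistent intermediate, in which silylation of the terminal epoxide oxygen lets the internal epoxide oxygen open it at the tertiary carbon to close the oxepane (C3 retained as R), the enol ether carbon then displaces that oxygen from its own tertiary carbon with inversion through a chair arrangement to set the trans fusion (5aR,9aR), the C6 side chain ends equatorial (the stable epimer beside the ketone), and the enol silyl group departs as the triflate and carries the chain, so the step is a net isomerisation.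

Step 9
Reactants: 15 bicyclic ketone
Product: 16 (3R,5aR,6S,9aR)-6-[2-(benzyloxy)ethyl]-3-[(tert-butyldimethylsilyl)oxy]-2,2,5a-trimethyl-7-methylidenedecahydro-1-benzoxepine
Conditions: Ph3PCH3Br, KOt-Bu, toluene, 0 to 80 °C
Reagents that add atoms: methyltriphenylphosphonium bromide, C[P+](c1ccccc1)(c1ccccc1)c1ccccc1.[Br-]
Why: Wittig methylenation with the small non-stabilised ylide installs the carbon of the C7 methyl group, and the adjacent C6 centre already has its more stable equatorial configuration, so the basic medium cannot erode it.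

Step 10
Reactants: 16 exocyclic alkene
Product: 17 2-(Bx-OTBS)ethan-1-ol, that is 2-[(3R,5aR,6S,7S,9aR)-3-[(tert-butyldimethylsilyl)oxy]-2,2,5a,7-tetramethyldecahydro-1-benzoxepin-6-yl]ethan-1-ol
Conditions: H2 (3 atm), Pd(OH)2/C, EtOAc–EtOH, 25 °C
Reagents that add atoms: none
Why: Heterogeneous catalytic hydrogenation should deliver hydrogen to the exocyclic alkene from the face opposite the axial C5a methyl group, giving the axial 7S methyl group cis to it, and the same catalyst hydrogenolyses the benzyl ether to free the primary alcohol.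

Step 11
Reactants: 17 2-(Bx-OTBS)ethan-1-ol; 18 1-propynyllithium
Product: 20 (3R,5aR,6S,7S,9aR)-3-[(tert-butyldimethylsilyl)oxy]-2,2,5a,7-tetramethyl-6-(pent-3-yn-1-yl)decahydro-1-benzoxepine, via primary triflate 19 (not isolated)
Conditions: Tf2O, 2,6-lutidine, CH2Cl2, −78 °C; then 18, THF–DMPU, −78 to 0 °C
Reagents that add atoms: none
Why: Triflation of the unhindered primary alcohol and SN2 displacement by the lithium acetylide forms the C11–C9 bond and completes the five-carbon arm without disturbing the hindered secondary silyl ether.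

Step 12
Reactants: 20 2-alkyne
Product: 22 (3R,5aR,6S,7S,9aR)-3-[(tert-butyldimethylsilyl)oxy]-6-[(3E)-4-iodopent-3-en-1-yl]-2,2,5a,7-tetramethyldecahydro-1-benzoxepine, via alkenylzirconocene chloride 21 (not isolated)
Conditions: Cp2Zr(H)Cl (2 equiv), THF, 25 to 45 °C; then I2, 0 °C
Reagents that add atoms: iodine, II
Why: Hydrozirconation with Cp2Zr(H)Cl adds Zr–H syn across the alkyne and, after equilibration with the excess reagent, leaves zirconium on the less hindered methyl-bearing carbon, and iodinolysis with retention should give the E 2-iodoalkene.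

Step 13
Reactants: 22 (E)-alkenyl iodide; 6 (1R,4S)-3,3-dimethoxy-5-methylbicyclo[2.2.2]oct-5-en-2-one
Product: 24 (1R,2S,4S)-2-[(2E)-5-(Bx-OTBS)pent-2-en-2-yl]-3,3-dimethoxy-5-methylbicyclo[2.2.2]oct-5-en-2-ol, via alkenyllithium 23 (not isolated)
Conditions: t-BuLi (2 equiv), Et2O, −78 °C; then 6, Et2O–THF, −78 to −40 °C; aqueous NH4Cl
Reagents that add atoms: none
Why: Iodine–lithium exchange with retention of alkene geometry and 1,2-addition to the non-enolisable ketone, which is approached from the face of the C5=C6 bridge because the ethano bridge shields the other one, so that the alkenyl group ends syn to the ring alkene and the carbinol carbon becomes S.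

Step 14
Reactants: 24 (1R,2S,4S)-2-alkenylbicyclooctenol
Product: 27 cis-fused 9-[2-(Bx-OTBS)ethyl]-6,6-dimethoxy-8,10-dimethyldecal-1-en-7-one (5-H cis to 10-CH3; 9-side chain trans to 10-CH3; C8 epimers), via potassium alkoxide 25 (not isolated), via potassium enolate 26 (not isolated)
Conditions: KH, 18-crown-6, THF, 0 to 25 °C; then aqueous NH4Cl, 0 °C
Reagents that add atoms: none
Why: Deprotonation by KH in the presence of 18-crown-6 gives the ion-pair-separated alkoxide 25, in which the oxyanion weakens the adjacent C7–C2 bond and drives a concerted [3,3] sigmatropic shift across the 1,5-diene C9=C8–C7–C2–C1=C10, so that C9 bonds to C10 as C7–C2 breaks and the enolate 26 results, which is protonated to 27 on work-up. The closest known reaction type is the anionic oxy-Cope rearrangement of 2-alkenylbicyclo[2.2.2]oct-5-en-2-ols obtained from masked o-benzoquinone cycloadducts, which gives cis-fused decalins. Ring B (C5–C6–C7–C8–C9–C10) closes by this sigmatropic C9–C10 bond formation through the boat-like six-centre transition state enforced by the bicycle, suprafacial on both allyl units, and release of the bicyclic strain together with enolate formation makes it irreversible. The new quaternary centre C10 is controlled by bridgehead C5, because C9 can reach only the face of the C1=C10 alkene that is turned towards the C6–C7 bridge, which makes the ring fusion cis and copies the configuration of 6 to C10 as the target requires. C9 follows from the E alkene geometry and the boat arrangement and C8 from the protonation, and both are removed in step 15. The selectivity needed is the placement of the alkenyl group syn to the ring alkene, secured by the facial course of step 13, together with a base-stable periphery, secured by the C6 ketal, the silyl ether and the saturated left half.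

Step 15
Reactants: 27 cis-fused decal-1-en-7-one
Product: 29 9-[2-(Bx-OTBS)ethyl]-6,6-dimethoxy-8,10-dimethyldecala-1,8-dien-7-one (5-H cis to 10-CH3), via trimethylsilyl enol ether 28 (not isolated)
Conditions: KN(SiMe3)2, THF, −78 °C; Me3SiCl; then Pd(OAc)2 (1.1 equiv), MeCN, 25 °C
Reagents that add atoms: none
Why: Saegusa–Ito oxidation, in which the ketone can enolise only towards C8 because C6 is quaternary and the palladium enolate formed from 28 loses the C9 hydrogen by β-hydride elimination to give the conjugated tetrasubstituted C8=C9 enone, which removes the C8 and C9 stereocentres.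

Step 16
Reactants: 29 decala-1,8-dien-7-one
Product: 30 9-[2-(Bx-OTBS)ethyl]-6,6-dimethoxy-8,10-dimethyldecala-1,8-diene-3,7-dione
Conditions: CrO3, 3,5-dimethylpyrazole, CH2Cl2, −20 °C
Reagents that add atoms: chromium trioxide, O=[Cr](=O)=O
Why: Allylic oxidation of the ring A alkene, for which C3 is the only allylic CH2 (C10 is quaternary) and the less hindered end of the allyl system, so that the C1=C2–C3=O enone should form while the electron-poor C8=C9 enone resists the electrophilic oxidant.

Step 17
Reactants: 30 decala-1,8-diene-3,7-dione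
Product: 32 9-[2-(Bx-OTBS)ethyl]-6,6-dimethoxy-4,4,8,10-tetramethyldecala-1,8-diene-3,7-dione, via monomethyl enone 31 (not isolated)
Conditions: LiN(i-Pr)2 (1.1 equiv), THF, −78 °C; CH3I; then a second cycle of LiN(i-Pr)2 and CH3I with DMPU, −78 to 0 °C
Reagents that add atoms: iodomethane, CI
Why: Kinetic α′-enolate alkylation of an enone carried out twice, in which C4 is the only sp3 carbon bearing hydrogen next to either carbonyl group (C2 and C8 are vinylic and C6 is a ketal carbon), so that both methyl groups enter at C4 and this centre is not stereogenic.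

Step 18
Reactants: 32 4,4-dimethyl dienedione
Product: 33 9-[2-(Bx-OTBS)ethyl]-6,6-dimethoxy-4,4,8,10-tetramethyldecal-8-ene-3,7-dione
Conditions: H2 (1 atm), Pd/C, EtOAc, 25 °C
Reagents that add atoms: none
Why: Chemoselective catalytic hydrogenation, in which the disubstituted C1=C2 enone alkene is reduced far faster than the tetrasubstituted C8=C9 enone alkene, giving the saturated ring A 3-ketone without any new stereocentre.

Step 19
Reactants: 33 silyl-protected enedione
Product: 34 9-[2-(Bx-OH)ethyl]-6,6-dimethoxy-4,4,8,10-tetramethyldecal-8-ene-3,7-dione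
Conditions: HF·pyridine, THF, 0 to 25 °C
Reagents that add atoms: none
Why: Fluoride-mediated cleavage of the silyl ether frees the secondary hydroxyl group of the oxepane under conditions too weakly acidic and too dry to open the hindered α-keto ketal.

Step 20
Reactants: 34 oxepanol
Product: 35 9-[2-(Bx=O)ethyl]-6,6-dimethoxy-4,4,8,10-tetramethyldecal-8-ene-3,7-dione
Conditions: Dess–Martin periodinane, NaHCO3, CH2Cl2, 25 °C
Reagents that add atoms: none
Why: Dess–Martin oxidation converts the secondary alcohol into the oxepanone while the diosphenol is still masked as its ketal and therefore cannot be oxidised.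

Step 21
Reactants: 35 oxepanone ketal
Product: 37 CNP0302807.1 (target), via 6,7-diketone 36 (not isolated)
Conditions: 3 M aqueous HCl, THF, 50 °C
Reagents that add atoms: water, O
Why: Acid hydrolysis of the α-keto dimethyl ketal gives the C6,C7-dione 36, which tautomerises by loss of the C5 hydrogen to the fully conjugated diosphenol (C5=C6–OH, C7=O, C8=C9), the only enol available because C4 and C10 are quaternary, and no remaining stereocentre carries an acidic hydrogen.

Compound list

1 | creosol (2-methoxy-4-methylphenol) | COc1cc(C)ccc1O | starting material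
2 | phenyl vinyl sulfone | C=CS(=O)(=O)c1ccccc1 | starting material
3 | 6,6-dimethoxy-4-methylcyclohexa-2,4-dien-1-one (masked o-benzoquinone) | COC1(OC)C=C(C)C=CC1=O | intermediate
4 | racemic 3,3-dimethoxy-5-methyl-7-(phenylsulfonyl)bicyclo[2.2.2]oct-5-en-2-one, sulfonyl group syn to the C5=C6 bridge (one enantiomer drawn) | O=C1C(OC)(OC)[C@H]2C[C@H](S(=O)(=O)c3ccccc3)[C@@H]1C=C2C | intermediate
5 | racemic 3,3-dimethoxy-5-methylbicyclo[2.2.2]oct-5-en-2-one | O=C1C(OC)(OC)C2CCC1C=C2C | intermediate
6 | (1R,4S)-3,3-dimethoxy-5-methylbicyclo[2.2.2]oct-5-en-2-one | O=C1C(OC)(OC)[C@H]2CC[C@@H]1C=C2C | intermediate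
7 | (E)-geranylacetone | CC(=O)CC/C=C(\C)CCC=C(C)C | starting material
8 | (5R,6R,9R)-5,6:9,10-diepoxy-6,10-dimethylundecan-2-one | CC(=O)CC[C@H]1O[C@]1(C)CC[C@H]1OC1(C)C | intermediate
9 | benzyloxyacetaldehyde | O=CCOCc1ccccc1 | starting material
10 | terminal lithium enolate of 8 | C=C(O[Li])CC[C@H]1O[C@]1(C)CC[C@H]1OC1(C)C | intermediate
11 | (7R,8R,11R)-1-(benzyloxy)-7,8:11,12-diepoxy-2-hydroxy-8,12-dimethyltridecan-4-one (C2 epimers) | OC(COCc1ccccc1)CC(=O)CC[C@H]1O[C@]1(C)CC[C@H]1OC1(C)C | intermediate
12 | C2 methanesulfonate of 11 (C2 epimers) | CS(=O)(=O)OC(COCc1ccccc1)CC(=O)CC[C@H]1O[C@]1(C)CC[C@H]1OC1(C)C | intermediate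
13 | (2E,7R,8R,11R)-1-(benzyloxy)-7,8:11,12-diepoxy-8,12-dimethyltridec-2-en-4-one | O=C(/C=C/COCc1ccccc1)CC[C@H]1O[C@]1(C)CC[C@H]1OC1(C)C | intermediate
14 | tert-butyl{[(3Z,7R,8R,11R)-1-(benzyloxy)-7,8:11,12-diepoxy-8,12-dimethyltridec-3-en-4-yl]oxy}dimethylsilane | CC(C)(C)[Si](C)(C)O/C(=C\CCOCc1ccccc1)CC[C@H]1O[C@]1(C)CC[C@H]1OC1(C)C | intermediate
15 | (3R,5aR,6R,9aR)-6-[2-(benzyloxy)ethyl]-3-[(tert-butyldimethylsilyl)oxy]-2,2,5a-trimethyloctahydro-1-benzoxepin-7(2H)-one (trans-fused, side chain cis to the 5a-methyl) | c1ccccc1COCC[C@H]2C(=O)CC[C@H]3OC(C)(C)[C@H](O[Si](C)(C)C(C)(C)C)CC[C@@]32C | intermediate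
16 | (3R,5aR,6S,9aR)-6-[2-(benzyloxy)ethyl]-3-[(tert-butyldimethylsilyl)oxy]-2,2,5a-trimethyl-7-methylidenedecahydro-1-benzoxepine | c1ccccc1COCC[C@H]2C(=C)CC[C@H]3OC(C)(C)[C@H](O[Si](C)(C)C(C)(C)C)CC[C@@]32C | intermediate
17 | 2-[(3R,5aR,6S,7S,9aR)-3-[(tert-butyldimethylsilyl)oxy]-2,2,5a,7-tetramethyldecahydro-1-benzoxepin-6-yl]ethan-1-ol | OCC[C@H]1[C@@H](C)CC[C@H]2OC(C)(C)[C@H](O[Si](C)(C)C(C)(C)C)CC[C@@]21C | intermediate
18 | 1-propynyllithium | [Li]C#CC | starting material
19 | trifluoromethanesulfonate of 17 | O=S(=O)(OCC[C@H]1[C@@H](C)CC[C@H]2OC(C)(C)[C@H](O[Si](C)(C)C(C)(C)C)CC[C@@]21C)C(F)(F)F | intermediate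
20 | (3R,5aR,6S,7S,9aR)-3-[(tert-butyldimethylsilyl)oxy]-2,2,5a,7-tetramethyl-6-(pent-3-yn-1-yl)decahydro-1-benzoxepine | CC#CCC[C@H]1[C@@H](C)CC[C@H]2OC(C)(C)[C@H](O[Si](C)(C)C(C)(C)C)CC[C@@]21C | intermediate
21 | (E)-alkenylzirconocene chloride from 20, zirconium on the methyl-bearing carbon | C/C(=C\CC[C@H]1[C@@H](C)CC[C@H]2OC(C)(C)[C@H](O[Si](C)(C)C(C)(C)C)CC[C@@]21C)[Zr](Cl)(C1C=CC=C1)C1C=CC=C1 | intermediate
22 | (3R,5aR,6S,7S,9aR)-3-[(tert-butyldimethylsilyl)oxy]-6-[(3E)-4-iodopent-3-en-1-yl]-2,2,5a,7-tetramethyldecahydro-1-benzoxepine | C/C(I)=C\CC[C@H]1[C@@H](C)CC[C@H]2OC(C)(C)[C@H](O[Si](C)(C)C(C)(C)C)CC[C@@]21C | intermediate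
23 | alkenyllithium from 22 (geometry retained) | C/C([Li])=C\CC[C@H]1[C@@H](C)CC[C@H]2OC(C)(C)[C@H](O[Si](C)(C)C(C)(C)C)CC[C@@]21C | intermediate
24 | (1R,2S,4S)-2-[(2E)-5-(Bx-OTBS)pent-2-en-2-yl]-3,3-dimethoxy-5-methylbicyclo[2.2.2]oct-5-en-2-ol (alkenyl group syn to the ring alkene) | C/C(=C\CC[C@H]3[C@@H](C)CC[C@H]4OC(C)(C)[C@H](O[Si](C)(C)C(C)(C)C)CC[C@@]43C)[C@]1(O)C(OC)(OC)[C@H]2CC[C@@H]1C=C2C | intermediate
25 | potassium alkoxide of 24 | C/C(=C\CC[C@H]3[C@@H](C)CC[C@H]4OC(C)(C)[C@H](O[Si](C)(C)C(C)(C)C)CC[C@@]43C)[C@]1([O-])C(OC)(OC)[C@H]2CC[C@@H]1C=C2C.[K+] | intermediate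
26 | potassium C7–C8 enolate of 27 | C([C@H]3[C@@H](C)CC[C@H]4OC(C)(C)[C@H](O[Si](C)(C)C(C)(C)C)CC[C@@]43C)C[C@H]1C(C)=C([O-])C(OC)(OC)[C@H]2CCC=C[C@@]12C.[K+] | intermediate
27 | cis-fused 9-[2-(Bx-OTBS)ethyl]-6,6-dimethoxy-8,10-dimethyldecal-1-en-7-one (5-H cis to 10-CH3, side chain trans to 10-CH3, C8 epimers) | C([C@H]3[C@@H](C)CC[C@H]4OC(C)(C)[C@H](O[Si](C)(C)C(C)(C)C)CC[C@@]43C)C[C@H]1C(C)C(=O)C(OC)(OC)[C@H]2CCC=C[C@@]12C | intermediate
28 | trimethylsilyl enol ether (C7–C8) of 27 | C([C@H]3[C@@H](C)CC[C@H]4OC(C)(C)[C@H](O[Si](C)(C)C(C)(C)C)CC[C@@]43C)C[C@H]1C(C)=C(O[Si](C)(C)C)C(OC)(OC)[C@H]2CCC=C[C@@]12C | intermediate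
29 | 9-[2-(Bx-OTBS)ethyl]-6,6-dimethoxy-8,10-dimethyldecala-1,8-dien-7-one (5-H cis to 10-CH3) | C([C@H]3[C@@H](C)CC[C@H]4OC(C)(C)[C@H](O[Si](C)(C)C(C)(C)C)CC[C@@]43C)CC1=C(C)C(=O)C(OC)(OC)[C@H]2CCC=C[C@@]12C | intermediate
30 | 9-[2-(Bx-OTBS)ethyl]-6,6-dimethoxy-8,10-dimethyldecala-1,8-diene-3,7-dione | C([C@H]3[C@@H](C)CC[C@H]4OC(C)(C)[C@H](O[Si](C)(C)C(C)(C)C)CC[C@@]43C)CC1=C(C)C(=O)C(OC)(OC)[C@H]2CC(=O)C=C[C@@]12C | intermediate
31 | 4-methyl derivative of 30 (C4 epimers) | C([C@H]3[C@@H](C)CC[C@H]4OC(C)(C)[C@H](O[Si](C)(C)C(C)(C)C)CC[C@@]43C)CC1=C(C)C(=O)C(OC)(OC)[C@H]2C(C)C(=O)C=C[C@@]12C | intermediate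
32 | 9-[2-(Bx-OTBS)ethyl]-6,6-dimethoxy-4,4,8,10-tetramethyldecala-1,8-diene-3,7-dione | C([C@H]3[C@@H](C)CC[C@H]4OC(C)(C)[C@H](O[Si](C)(C)C(C)(C)C)CC[C@@]43C)CC1=C(C)C(=O)C(OC)(OC)[C@H]2C(C)(C)C(=O)C=C[C@@]12C | intermediate
33 | 9-[2-(Bx-OTBS)ethyl]-6,6-dimethoxy-4,4,8,10-tetramethyldecal-8-ene-3,7-dione | C([C@H]3[C@@H](C)CC[C@H]4OC(C)(C)[C@H](O[Si](C)(C)C(C)(C)C)CC[C@@]43C)CC1=C(C)C(=O)C(OC)(OC)[C@H]2C(C)(C)C(=O)CC[C@@]12C | intermediate
34 | 9-[2-(Bx-OH)ethyl]-6,6-dimethoxy-4,4,8,10-tetramethyldecal-8-ene-3,7-dione | C([C@H]3[C@@H](C)CC[C@H]4OC(C)(C)[C@H](O)CC[C@@]43C)CC1=C(C)C(=O)C(OC)(OC)[C@H]2C(C)(C)C(=O)CC[C@@]12C | intermediate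
35 | 9-[2-(Bx=O)ethyl]-6,6-dimethoxy-4,4,8,10-tetramethyldecal-8-ene-3,7-dione | C([C@H]3[C@@H](C)CC[C@H]4OC(C)(C)C(=O)CC[C@@]43C)CC1=C(C)C(=O)C(OC)(OC)[C@H]2C(C)(C)C(=O)CC[C@@]12C | intermediate
36 | 9-[2-(Bx=O)ethyl]-4,4,8,10-tetramethyldecal-8-ene-3,6,7-trione (6,7-diketo tautomer of the target) | C([C@H]3[C@@H](C)CC[C@H]4OC(C)(C)C(=O)CC[C@@]43C)CC1=C(C)C(=O)C(=O)[C@H]2C(C)(C)C(=O)CC[C@@]12C | intermediate
37 | CNP0302807.1: 9-[2-(Bx=O)ethyl]-6-hydroxy-4,4,8,10-tetramethyldecala-5,8-diene-3,7-dione | CC1=C(CC[C@H]2[C@@H](C)CC[C@H]3OC(C)(C)C(=O)CC[C@@]32C)[C@]2(C)CCC(=O)C(C)(C)C2=C(O)C1=O | target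

Total step count: 21. Longest linear sequence: 18 steps (steps 4 to 21).

Steps most likely to fail

Step 17. The second C-methylation has to build a quaternary carbon beside the tertiary C5 and may be slow, so that O-methylation, proton transfer from the C11 position of the C7 enone or incomplete conversion compete. The fallback keeps the enolate but delivers the second carbon by cyclopropanation instead of SN2 alkylation. It sets out from 31, isolated after the first methylation cycle. Deprotonation with LiN(i-Pr)2 in the presence of Me3SiCl in THF at −78 °C should trap the C3–C4 enolate on oxygen as the 3-(trimethylsilyloxy)-1,3-diene F1 . Simmons–Smith cyclopropanation of F1 with Et2Zn and CH2I2 in toluene at 0 to 25 °C should attack the electron-rich enol ether double bond and give the siloxycyclopropane F2 as a mixture of cyclopropane diastereomers. Treatment of F2 with K2CO3 in MeOH at 25 °C should cleave the silyl ether and open the cyclopropanolate towards the primary carbon, which turns the ring CH2 into the second C4 methyl group, so that the fallback comes back to the route at 32.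

Step 15. Enolisation of the hindered ketone may be slow, or β-hydride elimination may take a hydrogen from the C8 methyl group and lead to the exocyclic enone. The fallback is halogenation followed by elimination under equilibrating conditions. It sets out from 27: KN(SiMe3)2 and then N-bromosuccinimide in THF at −78 °C should give the 8-bromo ketone F3 as a mixture of C8 epimers. Heating F3 with Li2CO3 and LiBr in DMF at 120 °C should eliminate HBr towards the more stable endocyclic alkene, so that the fallback comes back to the route at 29.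

Step 14. The hindered tertiary alkoxide may fragment by retro-addition (loss of the alkenyl anion) faster than it rearranges. The fallback is the neutral thermal siloxy-Cope rearrangement. It sets out from 24: silylation with N-(trimethylsilyl)imidazole in CH2Cl2 at 40 °C should give the tertiary trimethylsilyl ether F4 . Heating F4 in 1,2-dichlorobenzene at about 200 °C should take it through the same boat transition state directly to the trimethylsilyl enol ether, so that the fallback comes back to the route at 28, just before the Pd(OAc)2 oxidation of step 15.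

Further compounds

F1 | step 17 | 3-(trimethylsilyloxy)-1,3-diene from 31: 9-[2-(Bx-OTBS)ethyl]-6,6-dimethoxy-4,8,10-trimethyl-3-(trimethylsilyloxy)decala-1,3,8-trien-7-one | C([C@H]3[C@@H](C)CC[C@H]4OC(C)(C)[C@H](O[Si](C)(C)C(C)(C)C)CC[C@@]43C)CC1=C(C)C(=O)C(OC)(OC)[C@H]2C(C)=C(O[Si](C)(C)C)C=C[C@@]12C
F2 | step 17 | siloxycyclopropane from F1: 3,4-methano-bridged 9-[2-(Bx-OTBS)ethyl]-6,6-dimethoxy-4,8,10-trimethyl-3-(trimethylsilyloxy)decala-1,8-dien-7-one (cyclopropane diastereomers) | C([C@H]3[C@@H](C)CC[C@H]4OC(C)(C)[C@H](O[Si](C)(C)C(C)(C)C)CC[C@@]43C)CC1=C(C)C(=O)C(OC)(OC)[C@H]2C5(C)CC5(O[Si](C)(C)C)C=C[C@@]12C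
F3 | step 15 | 8-bromo derivative of 27 (C8 epimers) | C([C@H]3[C@@H](C)CC[C@H]4OC(C)(C)[C@H](O[Si](C)(C)C(C)(C)C)CC[C@@]43C)C[C@H]1C(C)(Br)C(=O)C(OC)(OC)[C@H]2CCC=C[C@@]12C
F4 | step 14 | trimethylsilyl ether of 24 | C/C(=C\CC[C@H]3[C@@H](C)CC[C@H]4OC(C)(C)[C@H](O[Si](C)(C)C(C)(C)C)CC[C@@]43C)[C@]1(O[Si](C)(C)C)C(OC)(OC)[C@H]2CC[C@@H]1C=C2C
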